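The runs are calculated for an exercise; noise was put on by code.

In a closed, stirred vessel at constant temperature a free catalyst turns starting material into target. These were the flasks, the readings and the questions:

| setting | noon | summer | dawn | winter | midnight |
|---|---|---|---|---|---|
| starting material | 0.0800 M | 0.0480 M | 0.0800 M | 0.160 M | 0.0800 M |
| free catalyst | 4.00 × 10⁻⁴ M | 4.00 × 10⁻⁴ M | 8.00 × 10⁻⁴ M | 4.00 × 10⁻⁴ M | 4.00 × 10⁻⁴ M |
| time |  |  |  |  | 41 h |

- noon run (time / h: [starting material] / M): 0.27: 0.0713; 0.52: 0.0654; 0.99: 0.0562; 1.9: 0.0464; 3.6: 0.0354; 6.8: 0.0283
- summer run (time / h: [starting material] / M): 0.27: 0.0436; 0.52: 0.0387; 0.99: 0.0324; 1.9: 0.0262; 3.6: 0.0192; 6.8: 0.0171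
- dawn run (time / h: [starting material] / M): 0.27: 0.0670; 0.52: 0.0558; 0.99: 0.0453; 1.9: 0.0346; 3.6: 0.0272; 6.8: 0.0256
- winter run (time / h: [starting material] / M): 0.27: 0.1435; 0.52: 0.1323; 0.99: 0.1146; 1.9: 0.0930; 3.6: 0.0699; 6.8: 0.0515

(readings scatter by 6 × 10⁻⁴ M)

* reaction order in [starting material] at the outset, round the charge of the noon run, defined at two percent of the starting material turned into target (one fixed amount of target, the same in the runs compared)
* reaction order in [free catalyst] at the outset, round the charge of the noon run, defined at two percent of the starting material turned into target
* starting material in the midnight run at 41 h, as a share of the starting material charged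

- Overall: starting material -> target, with free catalyst as catalyst.
- Constant volume, constant temperature.
- A reading of a species includes what of it is bound.
- An order is taken over about fifteen percent of the charge, up and down.

I turned the last question round: what would the readings have to show for the midnight flask, charged like the noon run, to stay at the share of its charge where the dawn run seemed to stop? The dawn run, with twice the catalyst of the noon run, stood at a third of its charge at 6.8 h. A true stop is the zero of the scale: two late readings of c(starting material) should differ by about the scatter of a difference, 8.49 × 10⁻⁴ M. The dawn run instead fell 0.00160 M from 3.6 h to 6.8 h, more than that scatter by a factor of 1.89, which is a weak sign but points away from a stop.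

I took that fall as a slow drain going with the square of c(starting material). I named its measure the drain constant, the rise of 1/c(starting material) per hour over the last interval of a run that looks finished (an apparent second-order rate constant). The dawn readings give 0.718 L mol⁻¹ h⁻¹. Starting from the last noon reading, 0.0283 M at 6.8 h, and running on to 41 h, it gave me 20.9% of the charge, and I committed to that.

The forecast gave orders of 0.87 and 0.92 and a share of 32%, higher than mine, holding that "the midnight run should sit at equilibrium".

The flask gave 0.60 in c(starting material), 1.0 in c(free catalyst) and 16.9% at 41 h.

    free catalyst + starting material ⇌ catalyst-substrate complex, settled at all times (9.430 L mol⁻¹)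
    catalyst-substrate complex ⇌ target + free catalyst (151.2 h⁻¹, 820.8 L mol⁻¹ h⁻¹)
    2 starting material → homo dimer (0.5652 L mol⁻¹ h⁻¹)
    free catalyst + starting material → spent catalyst + starting material (8.280 L mol⁻¹ h⁻¹)

So the midnight flask ended lower than my 20.9%, and the same fall from the last noon reading asks for 1.13 L mol⁻¹ h⁻¹ as its drain constant. In the dawn run target reached half of the charge at 1.95 h. With the nearest reading, 0.0346 M at 1.9 h, that leaves about 0.00540 M counted as neither starting material nor target. The drain constant, taken as second order from the charge to that dawn reading, covers about 0.00378 M of it.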